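**Retrosynthetic overview**

1. Last bond: the methylidene-bearing diene carbon is joined to the CH2CH2NHCO2Me arm by a Ni-catalysed ring-opening C(sp2)–O alkylation of the cyclic dienyl ether 18 with the B-alkyl-9-BBN 22 (made in the flask from N-vinyl carbamate 21).
2. Enabling feature: the carbinol O and the methylidene-bearing carbon are 1,5-related across the Z olefin, so the atoms O–CH–CH2–CH=CH–C(=CH2) close to a 6-methylidene-3,6-dihydro-2H-pyran. Its ring C=C is the Z olefin, its enol-ether C–O bond is the electrophile, and opening it frees the hydroxyl.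
3. 18 comes from Petasis methylenation of dihydropyranone 17, which comes from Stille sp3–sp2 coupling of chloromethylthiazole lactone 12 with pentadienylstannane 16; 12 comes from acrylate ring-closing metathesis.
4. The (R)-carbinol comes from Brown allylboration of the α-quaternary aldehyde 7; the thiazole comes from a Hantzsch synthesis (thioamide 2 + 1,3-dichloroacetone 3).
5. Ring order: thiazole (step 2); dihydropyranone (step 6, temporary); converted to the methylidene-dihydropyran (step 9); opened in step 11.

Key step: step 11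

Remark: by CIP analysis of the target SMILES the carbinol centre is (R), the conjugated diene olefin is Z and the skipped-diene olefin is E; all intermediates are drawn to match.
Remark: pyran numbering used below is O1, C2 (stereocentre), C3, C4=C5, C6 (bearing the exocyclic CH2). (+)-Ipc2BOMe, Cp2TiMe2, 9-BBN dimer, Ni(cod)2 and IPr·HCl are taken as purchased reagents.

**Step 1**
Reactants: 1 ethyl 2-cyano-2-methylpropanoate
Product: 2 ethyl 3-amino-2,2-dimethyl-3-thioxopropanoate
Conditions: (NH4)2S (20% aq.), MeOH, 50 °C, sealed vessel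
Reagents that add atoms: ammonium sulfide, [NH4+].[NH4+].[S-2]
Why: Thioamide formation by addition of hydrosulfide to the ester-activated nitrile should proceed under mild conditions that leave the hindered ethyl ester untouched.

**Step 2**
Reactants: 2 ethyl 3-amino-2,2-dimethyl-3-thioxopropanoate; 3 1,3-dichloroacetone
Product: 5 ethyl 2-[4-(chloromethyl)-1,3-thiazol-2-yl]-2-methylpropanoate, via 4-hydroxythiazoline adduct 4 (not isolated)
Conditions: EtOH, 70 °C; aq. NaHCO3 work-up
Reagents that add atoms: none
Why: Hantzsch thiazole synthesis (S-alkylation by one CH2Cl arm, ring closure on the ketone, acid-promoted dehydration of 4) should give the 2,4-disubstituted thiazole with the second CH2Cl arm left as the coupling handle.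

**Step 3**
Reactants: 5 ethyl 2-[4-(chloromethyl)-1,3-thiazol-2-yl]-2-methylpropanoate
Product: 7 2-[4-(chloromethyl)-1,3-thiazol-2-yl]-2-methylpropanal, via aluminium hemiacetal 6 (not isolated)
Conditions: DIBAL-H (1.2 equiv), CH2Cl2, −78 °C; Rochelle salt work-up
Reagents that add atoms: none
Why: Partial DIBAL-H reduction of an ester, in which the tetrahedral aluminium hemiacetal 6 (next to a quaternary carbon and chelated by the thiazole N) survives at −78 °C and collapses only on work-up, should stop at the non-enolisable aldehyde without reducing the C–Cl bond.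

**Step 4**
Reactants: 7 2-[4-(chloromethyl)-1,3-thiazol-2-yl]-2-methylpropanal
Product: 9 (3R)-2-[4-(chloromethyl)-1,3-thiazol-2-yl]-2-methylhex-5-en-3-ol, via O-diisopinocampheylborinate 8 (not isolated)
Conditions: (+)-Ipc2BOMe (from (−)-α-pinene), allylMgBr (0.95 equiv relative to boron), Et2O, 0 °C to rt; then 7, −78 °C; then 30% H2O2, aq. NaHCO3, 0 °C to rt
Reagents that add atoms: allylmagnesium bromide, C=CC[Mg]Br
Why: Brown asymmetric allylboration through a closed chair transition state, with the (−)-α-pinene-derived reagent adding to the Re face (the antipode of the reagent that gives (S)-2,2-dimethylhex-5-en-3-ol from pivalaldehyde), should set the (R)-carbinol, and the bicarbonate-buffered peroxide work-up is chosen to spare the CH2Cl group.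

**Step 5**
Reactants: 9 (3R)-2-[4-(chloromethyl)-1,3-thiazol-2-yl]-2-methylhex-5-en-3-ol; 10 acryloyl chloride
Product: 11 (3R)-2-[4-(chloromethyl)-1,3-thiazol-2-yl]-2-methylhex-5-en-3-yl prop-2-enoate
Conditions: i-Pr2NEt, DMAP (cat.), CH2Cl2, 0 °C
Reagents that add atoms: none
Why: DMAP-catalysed O-acylation of the hindered carbinol with the acid chloride should give the acrylate without touching the stereocentre or the CH2Cl group at 0 °C.

**Step 6**
Reactants: 11 (3R)-2-[4-(chloromethyl)-1,3-thiazol-2-yl]-2-methylhex-5-en-3-yl prop-2-enoate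
Product: 12 (6R)-6-{2-[4-(chloromethyl)-1,3-thiazol-2-yl]propan-2-yl}-5,6-dihydro-2H-pyran-2-one
Conditions: Grubbs II catalyst (5 mol%), CH2Cl2 (5 mM), 40 °C
Reagents that add atoms: none
Why: Ring-closing metathesis of the acrylate and homoallyl olefins should close the six-membered α,β-unsaturated δ-lactone, whose ring enforces the cis C=C that later becomes the Z olefin, and at this stage no other olefin competes.

**Step 7**
Reactants: 13 (E)-1,2-bis(tributylstannyl)ethene; 14 allyl bromide
Product: 16 tributyl[(1E)-penta-1,4-dien-1-yl]stannane, via (E)-2-(tributylstannyl)vinyllithium 15 (not isolated)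
Conditions: n-BuLi (1.0 equiv), THF, −78 °C; then CuBr·SMe2 (10 mol%), 14, −78 to 0 °C (the Bu4Sn formed is inert and may be carried along)
Reagents that add atoms: none
Why: Tin–lithium exchange on the (E)-bis-stannane proceeds with retention of olefin geometry, and the resulting vinyllithium should be allylated cleanly (copper-catalysed SN2 alkylation) to the skipped dienylstannane.

**Step 8**
Reactants: 12 (6R)-6-{2-[4-(chloromethyl)-1,3-thiazol-2-yl]propan-2-yl}-5,6-dihydro-2H-pyran-2-one; 16 tributyl[(1E)-penta-1,4-dien-1-yl]stannane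
Product: 17 (6R)-6-(2-{4-[(2E)-hexa-2,5-dien-1-yl]-1,3-thiazol-2-yl}propan-2-yl)-5,6-dihydro-2H-pyran-2-one
Conditions: Pd2(dba)3 (2.5 mol%), P(2-furyl)3 (10 mol%), NMP, 50 °C
Reagents that add atoms: none
Why: Migita–Kosugi–Stille sp3–sp2 coupling of the benzylic-type thiazolylmethyl chloride with the alkenylstannane should proceed with retention of the E geometry under neutral conditions that neither move the 1,4-diene into conjugation nor open the lactone.

**Step 9**
Reactants: 17 (6R)-6-(2-{4-[(2E)-hexa-2,5-dien-1-yl]-1,3-thiazol-2-yl}propan-2-yl)-5,6-dihydro-2H-pyran-2-one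
Product: 18 4-[(2E)-hexa-2,5-dien-1-yl]-2-{2-[(2R)-6-methylidene-3,6-dihydro-2H-pyran-2-yl]propan-2-yl}-1,3-thiazole
Conditions: Cp2TiMe2 (2.5 equiv), toluene containing 1% pyridine, 65 °C, dark; filtration through basic alumina (Et3N-treated), used at once
Reagents that add atoms: dimethyltitanocene (Petasis reagent), C[Ti](C)(C1C=CC=C1)C1C=CC=C1
Why: Petasis methylenation (carbonyl olefination by Cp2Ti=CH2 through an oxatitanacyclobutane) converts lactone carbonyls into exocyclic enol ethers under non-acidic, non-basic conditions, so the 2-alkoxy-1,3-diene should form without touching the thiazole or the skipped diene.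

**Step 10**
Reactants: 10 acryloyl chloride
Product: 21 methyl N-vinylcarbamate (methyl N-ethenylcarbamate), via acryloyl azide 19 (not isolated), via vinyl isocyanate 20 (not isolated)
Conditions: NaN3, phase-transfer catalyst, toluene/H2O, 0 °C; dried azide solution added slowly to toluene at 105 °C (phenothiazine); vinyl isocyanate distilled into MeOH, Et3N (cat.), 0 °C
Reagents that add atoms: sodium azide, [Na+].[N-]=[N+]=[N-]; methanol, CO
Why: Acyl azide formation, Curtius rearrangement to vinyl isocyanate and trapping by methanol should give the N-vinyl carbamate, the standard route to this class of enecarbamates.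

**Step 11**
Reactants: 18 4-[(2E)-hexa-2,5-dien-1-yl]-2-{2-[(2R)-6-methylidene-3,6-dihydro-2H-pyran-2-yl]propan-2-yl}-1,3-thiazole; 21 methyl N-vinylcarbamate
Product: 24 methyl N-{(4Z,7R)-8-{4-[(2E)-hexa-2,5-dien-1-yl]-1,3-thiazol-2-yl}-7-hydroxy-8-methyl-3-methylidenenon-4-en-1-yl}carbamate, via B-alkyl-9-BBN 22 (not isolated), via O-borinate 23 (not isolated)
Conditions: 21 (2.2 equiv), 9-BBN dimer (2.0 equiv B–H), THF, 0 °C to rt (no B–H left); then 18, Ni(cod)2 (10 mol%), IPr·HCl (20 mol%), CsF (3 equiv), toluene/THF, 70 °C; aq. NaHCO3 work-up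
Reagents that add atoms: none
Why: Proposed new method: Ni(0)/NHC is expected to bind the 2-alkoxy-1,3-diene of 18 (exocyclic C=CH2 and ring C4=C5) in an η4 fashion and to insert into the enol-ether C6(sp2)–O1 bond, opening the pyran to a (1,3-dien-2-yl)nickel(II) alkoxide; the alkoxide (or fluoride) quaternises the boron of 22, the CH2CH2NHCO2Me group passes to nickel, and C(sp2)–C(sp3) reductive elimination releases the product as O-borinate 23, which is hydrolysed on work-up. The closest known reactions are the Ni-catalysed ring-opening cross-coupling of cyclic enol ethers with organomagnesium or organolithium reagents (Wenkert type) and the Ni/NHC-catalysed dealkoxylative alkylation of acyclic enol ethers and aryl ethers with B-alkyl-9-BBN reagents; what is new is their combination, ring opening of a cyclic 2-alkylidene enol ether by a functionalised alkylborane. No ring is closed and no stereocentre is formed: the step opens the temporary ring, frees the (R)-carbinol (its C–O bond is never broken) and builds the methylidene-bearing carbon with the whole carbamate arm in one operation. The Z geometry is inherited, not made, because the C4=C5 olefin is cis by virtue of the six-membered ring and is a spectator of the bond reorganisation. The selectivity required is insertion into the dienyl C–O bond rather than the thiazole C–S bonds, with no Ni–H isomerisation of the skipped diene; diene chelation directing nickel to C6–O1, the conjugated (activated) enol ether allowing a mild temperature, fast reductive elimination from the bulky NHC complex and the absence of residual B–H are relied on for this.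

**Compound list**

1 | ethyl 2-cyano-2-methylpropanoate | CCOC(=O)C(C)(C)C#N | starting material
2 | ethyl 3-amino-2,2-dimethyl-3-thioxopropanoate | CCOC(=O)C(C)(C)C(N)=S | intermediate
3 | 1,3-dichloroacetone | ClCC(=O)CCl | starting material
4 | ethyl 2-[4-(chloromethyl)-4-hydroxy-4,5-dihydro-1,3-thiazol-2-yl]-2-methylpropanoate | CCOC(=O)C(C)(C)C1=NC(O)(CCl)CS1 | intermediate (not isolated)
5 | ethyl 2-[4-(chloromethyl)-1,3-thiazol-2-yl]-2-methylpropanoate | CCOC(=O)C(C)(C)c1nc(CCl)cs1 | intermediate
6 | diisobutylaluminium hemiacetal of 5 | CCOC(O[Al](CC(C)C)CC(C)C)C(C)(C)c1nc(CCl)cs1 | intermediate (not isolated)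
7 | 2-[4-(chloromethyl)-1,3-thiazol-2-yl]-2-methylpropanal | ClCc1csc(C(C)(C)C=O)n1 | intermediate
8 | O-diisopinocampheylborinate of 9 | ClCc1csc(C(C)(C)[C@H](OB([C@H]2C[C@H]3C[C@@H]([C@@H]2C)C3(C)C)[C@H]2C[C@H]3C[C@@H]([C@@H]2C)C3(C)C)CC=C)n1 | intermediate (not isolated)
9 | (3R)-2-[4-(chloromethyl)-1,3-thiazol-2-yl]-2-methylhex-5-en-3-ol | ClCc1csc(C(C)(C)[C@H](O)CC=C)n1 | intermediate
10 | acryloyl chloride | C=CC(=O)Cl | starting material
11 | (3R)-2-[4-(chloromethyl)-1,3-thiazol-2-yl]-2-methylhex-5-en-3-yl prop-2-enoate | ClCc1csc(C(C)(C)[C@H](OC(=O)C=C)CC=C)n1 | intermediate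
12 | (6R)-6-{2-[4-(chloromethyl)-1,3-thiazol-2-yl]propan-2-yl}-5,6-dihydro-2H-pyran-2-one | ClCc1csc(C(C)(C)[C@H]2CC=CC(=O)O2)n1 | intermediate
13 | (E)-1,2-bis(tributylstannyl)ethene | CCCC[Sn](CCCC)(CCCC)/C=C/[Sn](CCCC)(CCCC)CCCC | starting material
14 | allyl bromide | C=CCBr | starting material
15 | (E)-2-(tributylstannyl)vinyllithium | [Li]/C=C/[Sn](CCCC)(CCCC)CCCC | intermediate (not isolated)
16 | tributyl[(1E)-penta-1,4-dien-1-yl]stannane | C=CC/C=C/[Sn](CCCC)(CCCC)CCCC | intermediate
17 | (6R)-6-(2-{4-[(2E)-hexa-2,5-dien-1-yl]-1,3-thiazol-2-yl}propan-2-yl)-5,6-dihydro-2H-pyran-2-one | C=CC/C=C/Cc1csc(C(C)(C)[C@H]2CC=CC(=O)O2)n1 | intermediate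
18 | 4-[(2E)-hexa-2,5-dien-1-yl]-2-{2-[(2R)-6-methylidene-3,6-dihydro-2H-pyran-2-yl]propan-2-yl}-1,3-thiazole | C=CC/C=C/Cc1csc(C(C)(C)[C@H]2CC=CC(=C)O2)n1 | intermediate
19 | acryloyl azide | C=CC(=O)N=[N+]=[N-] | intermediate (not isolated)
20 | vinyl isocyanate | C=CN=C=O | intermediate (not isolated)
21 | methyl N-vinylcarbamate | C=CNC(=O)OC | intermediate
22 | methyl N-[2-(9-borabicyclo[3.3.1]nonan-9-yl)ethyl]carbamate | COC(=O)NCCB1C2CCCC1CCC2 | intermediate (not isolated)
23 | O-(9-borabicyclo[3.3.1]nonan-9-yl) borinate of the target | C=CC/C=C/Cc1csc(C(C)(C)[C@H](OB2C3CCCC2CCC3)C/C=C\C(=C)CCNC(=O)OC)n1 | intermediate (not isolated)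
24 | methyl N-{(4Z,7R)-8-{4-[(2E)-hexa-2,5-dien-1-yl]-1,3-thiazol-2-yl}-7-hydroxy-8-methyl-3-methylidenenon-4-en-1-yl}carbamate | C=CC/C=C/Cc1csc(C(C)(C)[C@H](O)C/C=C\C(=C)CCNC(=O)OC)n1 | target

**Step count and risks**

Total step count: 11 (steps 7 and 10 prepare the two coupling partners).
Longest linear sequence: 9 steps (1, 2, 3, 4, 5, 6, 8, 9, 11).

Steps most likely to fail:

1. Step 11 (Proposed new method). Oxidative addition into the dienyl C–O bond may be too slow compared with catalyst binding or C–S insertion at the thiazole, and nickel hydride arising from β-hydride elimination may isomerise the skipped diene. The fallback uses known chemistry, sets out from lactone 17 and returns to the route at 24. Lactone 17 is opened with Me(MeO)NH·HCl/Me3Al to the (2Z)-hydroxy Weinreb amide F1. Silylation (TBSOTf, 2,6-lutidine) gives the silyl ether F2, and MeMgBr gives the (Z)-enone F3. Kinetic enolisation (KHMDS, THF, −78 °C) and trapping with PhNTf2 give the 2-triflyloxy-1,3-diene F4. Pd-catalysed B-alkyl Suzuki–Miyaura coupling with borane 22 (PdCl2(dppf), AsPh3, K3PO4, DMF/THF/H2O, rt) gives the O-TBS derivative F5 of the target, and TBAF then gives 24.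

2. Step 9. The exocyclic dienyl ether may hydrolyse or isomerise to the endocyclic 2H-pyran during the reaction or on isolation. The fallback sets out from 17 and returns at 18. 1,2-Reduction with DIBAL-H (−78 °C) gives the lactol F6. Ohira–Bestmann homologation (dimethyl (1-diazo-2-oxopropyl)phosphonate, K2CO3, MeOH) gives the (Z)-enynol F7. 6-exo-dig cycloisomerisation of the alkynol (gold(I) catalyst, CH2Cl2, 0 °C, Et3N quench) should then close the methylidene-dihydropyran 18 without a titanium reagent.

3. Step 4. Facial selectivity may be insufficient or addition slow at the neopentyl-type aldehyde, and the chloride may be displaced during the oxidative work-up. The fallback sets out from 7 and returns at 9. Barbier allylation (Zn, allyl bromide 14, THF/aq. NH4Cl) gives the racemic alcohol F8, and Dess–Martin oxidation gives the β,γ-unsaturated ketone F9. CBS reduction ((S)-Me-CBS, catecholborane, toluene, −78 °C) distinguishes the tertiary-alkyl flank from the allyl flank and should return the (R)-alcohol 9.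

**Further compounds**

F1 | step 11 | (2Z,5R)-6-{4-[(2E)-hexa-2,5-dien-1-yl]-1,3-thiazol-2-yl}-5-hydroxy-N-methoxy-N,6-dimethylhept-2-enamide | C=CC/C=C/Cc1csc(C(C)(C)[C@H](O)C/C=C\C(=O)N(C)OC)n1
F2 | step 11 | 5-O-tert-butyldimethylsilyl ether of F1 | C=CC/C=C/Cc1csc(C(C)(C)[C@H](O[Si](C)(C)C(C)(C)C)C/C=C\C(=O)N(C)OC)n1
F3 | step 11 | (3Z,6R)-6-(tert-butyldimethylsilyloxy)-7-{4-[(2E)-hexa-2,5-dien-1-yl]-1,3-thiazol-2-yl}-7-methyloct-3-en-2-one | C=CC/C=C/Cc1csc(C(C)(C)[C@H](O[Si](C)(C)C(C)(C)C)C/C=C\C(C)=O)n1
F4 | step 11 | (3Z,6R)-6-(tert-butyldimethylsilyloxy)-7-{4-[(2E)-hexa-2,5-dien-1-yl]-1,3-thiazol-2-yl}-7-methylocta-1,3-dien-2-yl trifluoromethanesulfonate | C=CC/C=C/Cc1csc(C(C)(C)[C@H](O[Si](C)(C)C(C)(C)C)C/C=C\C(=C)OS(=O)(=O)C(F)(F)F)n1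
F5 | step 11 | O-tert-butyldimethylsilyl derivative of the target | C=CC/C=C/Cc1csc(C(C)(C)[C@H](O[Si](C)(C)C(C)(C)C)C/C=C\C(=C)CCNC(=O)OC)n1
F6 | step 9 | (6R)-6-(2-{4-[(2E)-hexa-2,5-dien-1-yl]-1,3-thiazol-2-yl}propan-2-yl)-5,6-dihydro-2H-pyran-2-ol (anomer mixture) | C=CC/C=C/Cc1csc(C(C)(C)[C@H]2CC=CC(O)O2)n1
F7 | step 9 | (3R,5Z)-2-{4-[(2E)-hexa-2,5-dien-1-yl]-1,3-thiazol-2-yl}-2-methyloct-5-en-7-yn-3-ol | C=CC/C=C/Cc1csc(C(C)(C)[C@H](O)C/C=C\C#C)n1
F8 | step 4 | racemic 2-[4-(chloromethyl)-1,3-thiazol-2-yl]-2-methylhex-5-en-3-ol | ClCc1csc(C(C)(C)C(O)CC=C)n1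
F9 | step 4 | 2-[4-(chloromethyl)-1,3-thiazol-2-yl]-2-methylhex-5-en-3-one | ClCc1csc(C(C)(C)C(=O)CC=C)n1
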